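## Structural features

The target is one benzene ring with five substituents and a single ring hydrogen. With the ring numbered C1 (CHO), C2 (side chain), C3 (OH), C4 (OMe), C5 (H), C6 (OH), the C3 and C6 hydroxyls are para, so the core is a formylated methoxyhydroquinone whose C6 hydroxyl is hydrogen-bonded to the aldehyde. The side chain is a 2-acetoxytridecyl group joined through its C1' methylene to C2. Its only stereocentre, C2' (R), is homobenzylic, has no neighbouring stereocentre and no acidic hydrogen, so it can be bought and carried through. The fragile groups are the hydroquinone (oxidized to the quinone by air and by most oxidants), the aryl aldehyde (reducible, also under hydrogenolysis) and the secondary acetate (lost to alkoxide or hydride). There is also latent ring-chain chemistry between O-2' and C1: a free C2' hydroxyl closes onto a C1 ester to give the dihydroisocoumarin and onto a C1 aldehyde to give the lactol, so the acetate must be installed while C1 is neither. The real difficulty is placing five contiguous substituents with three differently treated oxygens (C3 free, C4 methylated, C6 free) and ordering the redox changes at C1 around the acetate and the hydroquinone. The key step exploits three facts: O-C4, H-C5 and O-C6 form the pattern of a cyclohexane-1,3-dione; the carboxyl-level C1 beside the alkyl-bearing C2 is what a malonate carbon becomes after adding to the β-carbon of an enone; and the C3 oxygen is then the α-oxygen of that enone.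

## Logic of the disconnections

19 back to 18: the O-CH2Ph bond at C3 is cut last. Until then every intermediate is a mono-phenol that cannot form a quinone, so the MnO2 step is possible. The demand is a debenzylation that spares the aldehyde and the acetate.

18 back to 17 and 16: the C1 aldehyde is traced to the benzylic alcohol, and the phenol/benzylic alcohol pair to its isopropylidene acetal (the two acetal C-O bonds are cut). This is done because the acetate has to be installed while C1 is a benzylic ether; at the ester level the free C2' hydroxyl would lactonize and at the aldehyde level it would form the lactol. The demands are a benzylic oxidation that leaves the electron-rich phenol alone and an acetal hydrolysis that leaves the acetate alone.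

16 back to 14 (through 15): the O-acetyl bond is exchanged for the O-Si bond. This reduces the problem to a silyl ether that is inert to everything earlier; the forward demand is only fluoride cleavage and acylation, with no bond to C2' broken.

14 back to 13 and 12: the acetonide C-O bonds and the two C1-H bonds are removed, returning to the salicylate ester. One protecting group covers both the phenol and the benzylic hydroxyl. The demand is a hydride reduction of a hindered, chelated ester that does not over-reduce through an ortho-quinone methide.

12 back to 11: the O-CH3 bond at C4 and one ring unsaturation are removed (two hydrogens returned to C1 and C2). This turns a pentasubstituted arene into a dione whose substituents are all already in place, and lets I2 in methanol aromatize and differentiate O-4 from O-6 in one operation. The demand is etherification at the non-chelated C4 oxygen only, and survival of the side-chain silyl ether in methanolic HI. A tert-butyldimethylsilyl ether is not safe there, because I2 in methanol is itself a standard reagent for cleaving such ethers, and the freed hydroxyl would lactonize onto the C1 ester. The silyl group is therefore changed to tert-butyldiphenylsilyl from the start, in 3, 4, 8 and 11.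

11 back to 8 and 9 (through 10): C1-C2 and C5-C6 are cut. The ring falls into a malonate and a linear α-benzyloxy enone that already carries the side chain and its stereocentre. The demand is conjugate addition faster than γ-deprotonation of 8. A silyloxide is a competent leaving group (silanols are more acidic than alcohols), so the protection against its loss is kinetic: little free methoxide and a soft nucleophile.

8 back to 4 and 7: the C2=C3 double bond of the future ring is cut by Horner-Wadsworth-Emmons logic. This separates a three-carbon acetyl/alkoxy unit from the chiral aldehyde. The demand is a base mild enough not to eliminate the β-silyloxy group of 4; alkene geometry is irrelevant.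

7 back to 5 and 6: the C-O bond at the phosphonate carbon is cut (carbenoid O-H insertion), which installs the future C3 oxygen already protected. 4 back to 3, 2 and 1: functional-group changes only; the stereocentre comes with 1 and no step touches a bond to it.

## Other disconnections considered

Alternative 1: The cut is at C2-C1' and C2'-C3', with C2' set by catalyst control. The forward step combines the vinyl boronate A3 and undecylmagnesium bromide A4 into an ate complex. With the aryl bromide A2, Pd(OAc)2, a MandyPhos ligand and NaOTf, this should undergo aryl-induced 1,2-migration of the undecyl group to give the boronate A1.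
- In its favour: it is highly convergent, and A2 should be reachable in about two steps. After the key step only stereoretentive C-B oxidation, acetylation, formylation at C1 and removal of the two isopropyl ethers remain.
- Better than the chosen plan on two points: the whole sequence would be roughly half as long, and the acetate is in place before any C1 carbonyl exists, so the lactone/lactol problem and the acetonide detour never arise.
- Against it: the bromide of A2 is flanked by an ortho isopropoxy group, a hindered partner for the metallate shift. The configuration at C2' depends on ligand control instead of a purchased centre. The late formylation must choose C1 over C5, and both positions are doubly activated by oxygen. The Lewis acids used for formylation and de-isopropylation must spare the acetate and the methyl ether.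
- Comparison: the chosen plan is more secure on arene regiochemistry, which it fixes by construction, and on configuration; Alternative 1 is better on step economy.

Alternative 2: The cut is at C2-C3 and C1-C6 across the ring. The forward step is a thermal Diels-Alder reaction of the silyloxyfuran A6 with the acetoxy ynal A7, followed by opening of the oxa-bridge and tautomerization to the arene A5.
- In its favour: this is the shortest conceivable route. The ring is formed at the correct oxidation level with the aldehyde, the acetate, the methyl ether and both hydroquinone oxygens in place, and only an aryl silyl ether remains to be cleaved.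
- Better than the chosen plan on step economy, redox economy and the acetate/aldehyde ordering problem, which does not arise. The stereocentre would again come from the chiral pool, so that point is equal.
- Against it: A6 is a very electron-rich, hydrolytically labile diene that tends to react with ynals in a stepwise vinylogous aldol or Michael sense, giving open-chain butenolides instead of arenes. The free aldehyde of A7 is a competing electrophile. The regiochemistry is electronically matched but untested for this pairing. The propargylic methylene next to the acetoxy carbon invites elimination on heating.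
- Comparison: the mechanism is far less predictable than a malonate annulation with close precedent, so the chosen plan trades length for reliability.

Alternative 3: The cut is at C1-C6, with C2-C3 made beforehand by adding the alkenyllithium from iodide A10 to the semisquarate A11. The forward step heats the resulting cyclobutenone A9 in toluene: electrocyclic opening to a dienylketene, closure of the ketene carbon onto the alkene terminus and enolization give the hydroquinone A8.
- In its favour: the substitution pattern is unambiguous by construction, the methyl ether is present from the start, and both hydroxyls appear at the hydroquinone level without an aromatization step.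
- Equal or better than the chosen plan on the C1 problem: the aldehyde arrives as an acetal, which prevents lactol formation as well as the acetonide does and needs no reduction/oxidation pair.
- Against it: A11 and the stereodefined, regiodefined iodide A10 each need several steps. The organolithium addition must select the ketone carbonyl over the vinylogous ester carbonyl. A8 is a free, air-sensitive hydroquinone whose two phenols would be acetylated along with the side chain and would then have to be freed selectively.
- Comparison: overall length is about equal to the chosen plan. Alternative 3 is better on regiochemical certainty; the chosen plan is better on robustness, because it keeps the hydroquinone masked until the last step and uses no cryogenic organometallic chemistry.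

Key step: step 6

Remark: ring atoms are numbered as in the target throughout (C1 formyl carbon to C6), side-chain atoms C1' and C2'; enone 8 is carried on as whatever E/Z mixture the olefination delivers (Z drawn), since both geometries converge in step 6.

## Route

Step 1
Reactants: 1 (R)-3-hydroxytetradecanoic acid
Product: 2 methyl (R)-3-hydroxytetradecanoate
Conditions: MeOH, H2SO4 (cat.), 50 °C
Reagents that add atoms: methanol, CO
Why: Fischer esterification; the stereocentre carries no acidic hydrogen and no bond to it is broken, so the R configuration of 1 is kept.

Step 2
Reactants: 2 methyl (R)-3-hydroxytetradecanoate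
Product: 3 methyl (R)-3-(tert-butyldiphenylsilyloxy)tetradecanoate
Conditions: TBDPSCl, imidazole, DMF, rt
Reagents that add atoms: tert-butyl(chloro)diphenylsilane, CC(C)(C)[Si](Cl)(c1ccccc1)c1ccccc1
Why: Silylation of the secondary alcohol through the N-silylimidazolium ion. This silyl ether is chosen because it withstands the methanolic HI of step 7 far better than a tert-butyldimethylsilyl ether, and it gives the aliphatic intermediates a chromophore.

Step 3
Reactants: 3 methyl (R)-3-(tert-butyldiphenylsilyloxy)tetradecanoate
Product: 4 (R)-3-(tert-butyldiphenylsilyloxy)tetradecanal
Conditions: i-Bu2AlH (1.1 equiv), CH2Cl2, −78 °C; MeOH, then aq. Rochelle salt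
Reagents that add atoms: none
Why: Partial ester reduction; the aluminium hemiacetal of a β-silyloxy ester is stable at −78 °C and releases the aldehyde only on work-up. The carbinol centre is not enolizable and is unchanged.

Step 4
Reactants: 5 dimethyl (1-diazo-2-oxopropyl)phosphonate; 6 benzyl alcohol
Product: 7 dimethyl [1-(benzyloxy)-2-oxopropyl]phosphonate
Conditions: Rh2(OAc)4 (1 mol %), PhMe, 80 °C, slow addition of 5 to excess 6
Reagents that add atoms: none
Why: Rhodium carbenoid O-H insertion; the metal carbene from the diazo ketophosphonate is trapped by the alcohol faster than it rearranges when the diazo compound is kept dilute. The new centre is racemic and is destroyed in step 5.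

Step 5
Reactants: 4 (R)-3-(tert-butyldiphenylsilyloxy)tetradecanal; 7 dimethyl [1-(benzyloxy)-2-oxopropyl]phosphonate
Product: 8 (R,Z)-3-(benzyloxy)-6-(tert-butyldiphenylsilyloxy)heptadec-3-en-2-one
Conditions: LiCl, DBU, MeCN, 0 °C to rt
Reagents that add atoms: none
Why: Horner-Wadsworth-Emmons olefination under LiCl/amine conditions, mild enough not to eliminate the β-silyloxy group of 4. The α-alkoxy phosphonate should give mainly the Z enol ether (acyl group and chain trans), but either geometry serves.

Step 6
Reactants: 8 (R,Z)-3-(benzyloxy)-6-(tert-butyldiphenylsilyloxy)heptadec-3-en-2-one; 9 dimethyl malonate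
Product: 11 methyl 5-(benzyloxy)-2-hydroxy-4-oxo-6-[(R)-2-(tert-butyldiphenylsilyloxy)tridecyl]cyclohex-1-ene-1-carboxylate, via Michael adduct 10 (not isolated)
Conditions: 9 (1.5 equiv) premixed with NaOMe (1.4 equiv), MeOH, 0 °C to rt; then reflux; cold 1 M HCl
Reagents that add atoms: none
Why: Sodiomalonate adds 1,4 to the β-carbon of 8 and forms C1-C2; protonation of the resulting α-benzyloxy ketone enolate gives 10. On heating, the ketone enolates equilibrate, and only the methyl-side enolate (future C5) can reach a malonate ester carbonyl, so its Claisen acylation forms C5-C6 with loss of methoxide. This closure is 6-(enolendo)-exo-trig, the favoured mode for enolate acylation, whereas the enolate at C3 could only close a four-membered ring. The product is a vinylogous acid much more acidic than methanol or malonate, so it is removed as its sodium enolate, and this pulls the reversible Michael and Claisen steps forward. The closest known reaction type is the Michael-Claisen annulation of malonates with β-substituted methyl vinyl ketones to 2-alkoxycarbonylcyclohexane-1,3-diones. The new sp3 centres at C1, C2 and C3 are not controlled (C1 and C3 equilibrate through enolates) and need not be, because all three become sp2 in step 7; the C2' centre lies away from every acidic hydrogen and is untouched. The step needs conjugate addition to beat carbonyl addition and, above all, γ-deprotonation of 8 with loss of silyloxide. The soft stabilized nucleophile, the slight deficit of methoxide relative to malonate and running the addition cold before heating should secure this. The α-benzyloxy group makes the β-carbon less electrophilic, so excess malonate and high concentration are used.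

Step 7
Reactants: 11 methyl 5-(benzyloxy)-2-hydroxy-4-oxo-6-[(R)-2-(tert-butyldiphenylsilyloxy)tridecyl]cyclohex-1-ene-1-carboxylate
Product: 12 methyl 3-(benzyloxy)-6-hydroxy-4-methoxy-2-[(R)-2-(tert-butyldiphenylsilyloxy)tridecyl]benzoate
Conditions: I2 (1.5 equiv), MeOH, 60 °C; aq. Na2S2O3
Reagents that add atoms: methanol, CO
Why: Iodine-methanol aromatization of a cyclohexane-1,3-dione. The HI formed catalyses methyl enol ether formation at the C4 oxygen, while the C6 oxygen stays in the hydrogen-bonded enol of the β-keto ester; iodination at the doubly activated C1 and loss of HI supply the third double bond. The bulky silyl ether and the benzyl ether should tolerate the dilute HI over a short reaction time.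

Step 8
Reactants: 12 methyl 3-(benzyloxy)-6-hydroxy-4-methoxy-2-[(R)-2-(tert-butyldiphenylsilyloxy)tridecyl]benzoate
Product: 13 4-(benzyloxy)-2-(hydroxymethyl)-5-methoxy-3-[(R)-2-(tert-butyldiphenylsilyloxy)tridecyl]phenol
Conditions: LiAlH4 (3 equiv), THF, 0 °C to rt; aq. Rochelle salt
Reagents that add atoms: none
Why: Hydride reduction of the hindered, chelated salicylate to the salicyl alcohol. The temperature is kept at or below rt so that the aluminium phenoxide-alkoxide does not collapse to an ortho-quinone methide and over-reduce.

Step 9
Reactants: 13 4-(benzyloxy)-2-(hydroxymethyl)-5-methoxy-3-[(R)-2-(tert-butyldiphenylsilyloxy)tridecyl]phenol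
Product: 14 6-(benzyloxy)-7-methoxy-2,2-dimethyl-5-[(R)-2-(tert-butyldiphenylsilyloxy)tridecyl]-4H-1,3-benzodioxine
Conditions: Me2C(OMe)2, PPTS (cat.), acetone, rt
Reagents that add atoms: 2,2-dimethoxypropane, COC(C)(C)OC
Why: Acid-catalysed transacetalization; the phenol and the ortho hydroxymethyl group close the six-membered benzodioxine. This removes both hydroxyls and the C1 oxidation level from play during the acetate exchange.

Step 10
Reactants: 14 6-(benzyloxy)-7-methoxy-2,2-dimethyl-5-[(R)-2-(tert-butyldiphenylsilyloxy)tridecyl]-4H-1,3-benzodioxine
Product: 16 (R)-1-[6-(benzyloxy)-7-methoxy-2,2-dimethyl-4H-1,3-benzodioxin-5-yl]tridecan-2-yl acetate, via secondary alcohol 15 (not isolated)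
Conditions: TBAF, THF, rt to 40 °C; then Ac2O, Et3N, DMAP (cat.), 0 °C to rt
Reagents that add atoms: acetic anhydride, CC(=O)OC(C)=O
Why: Fluoride cleaves the Si-O bond, and with C1 held as a benzylic ether the freed C2' hydroxyl has no carbonyl partner for lactone or lactol formation. DMAP-catalysed acyl transfer in the same flask then gives the acetate with retention, since no bond to C2' is broken.

Step 11
Reactants: 16 (R)-1-[6-(benzyloxy)-7-methoxy-2,2-dimethyl-4H-1,3-benzodioxin-5-yl]tridecan-2-yl acetate
Product: 17 (R)-1-[6-(benzyloxy)-3-hydroxy-2-(hydroxymethyl)-5-methoxyphenyl]tridecan-2-yl acetate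
Conditions: 1 M aq. HCl, THF, rt
Reagents that add atoms: none
Why: Hydrolysis of the isopropylidene acetal, which ionizes easily with help from the aryl oxygen; a secondary alkyl acetate is stable to dilute acid at rt. Any transient ortho-quinone methide is recaptured by water to the same product.

Step 12
Reactants: 17 (R)-1-[6-(benzyloxy)-3-hydroxy-2-(hydroxymethyl)-5-methoxyphenyl]tridecan-2-yl acetate
Product: 18 (R)-1-[6-(benzyloxy)-2-formyl-3-hydroxy-5-methoxyphenyl]tridecan-2-yl acetate
Conditions: MnO2 (activated, excess), CH2Cl2, rt
Reagents that add atoms: none
Why: Heterogeneous MnO2 oxidation, selective for the benzylic alcohol; it stops at the aldehyde, which is held by the hydrogen bond to the C6 hydroxyl. The acetate is inert, and the benzyl ether para to the phenol keeps the ring from going to the quinone.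

Step 13
Reactants: 18 (R)-1-[6-(benzyloxy)-2-formyl-3-hydroxy-5-methoxyphenyl]tridecan-2-yl acetate
Product: 19 (R)-1-(2-formyl-3,6-dihydroxy-5-methoxyphenyl)tridecan-2-yl acetate
Conditions: H2 (1 atm), 10% Pd/C, EtOAc, rt; filtration and concentration under argon
Reagents that add atoms: none
Why: Hydrogenolysis of the aryl benzyl ether should be much faster than reduction of the chelated, electron-rich aldehyde at 1 atm in a non-protic solvent. Toluene is the only by-product, and the hydroquinone is handled without air.

## Compound list

1 | (R)-3-hydroxytetradecanoic acid | CCCCCCCCCCC[C@H](CC(=O)O)O | starting material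
2 | methyl (R)-3-hydroxytetradecanoate | CCCCCCCCCCC[C@H](CC(=O)OC)O | intermediate
3 | methyl (R)-3-(tert-butyldiphenylsilyloxy)tetradecanoate | CCCCCCCCCCC[C@H](CC(=O)OC)O[Si](c1ccccc1)(c1ccccc1)C(C)(C)C | intermediate
4 | (R)-3-(tert-butyldiphenylsilyloxy)tetradecanal | CCCCCCCCCCC[C@H](CC=O)O[Si](c1ccccc1)(c1ccccc1)C(C)(C)C | intermediate
5 | dimethyl (1-diazo-2-oxopropyl)phosphonate | COP(=O)(OC)C(=[N+]=[N-])C(C)=O | starting material
6 | benzyl alcohol | OCc1ccccc1 | starting material
7 | dimethyl [1-(benzyloxy)-2-oxopropyl]phosphonate (racemic) | COP(=O)(OC)C(OCc1ccccc1)C(C)=O | intermediate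
8 | (R,Z)-3-(benzyloxy)-6-(tert-butyldiphenylsilyloxy)heptadec-3-en-2-one | CCCCCCCCCCC[C@H](C/C=C(\OCc1ccccc1)C(C)=O)O[Si](c1ccccc1)(c1ccccc1)C(C)(C)C | intermediate
9 | dimethyl malonate | COC(=O)CC(=O)OC | starting material
10 | dimethyl 2-[(6R)-3-(benzyloxy)-6-(tert-butyldiphenylsilyloxy)-2-oxoheptadecan-4-yl]malonate (mixture at C3 and C4) | CCCCCCCCCCC[C@H](CC(C(OCc1ccccc1)C(C)=O)C(C(=O)OC)C(=O)OC)O[Si](c1ccccc1)(c1ccccc1)C(C)(C)C | intermediate (not isolated)
11 | methyl 5-(benzyloxy)-2-hydroxy-4-oxo-6-[(R)-2-(tert-butyldiphenylsilyloxy)tridecyl]cyclohex-1-ene-1-carboxylate (enol form; ring centres C5 and C6 a mixture, left undefined) | COC(=O)C1=C(O)CC(=O)C(OCc2ccccc2)C1C[C@@H](CCCCCCCCCCC)O[Si](c1ccccc1)(c1ccccc1)C(C)(C)C | intermediate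
12 | methyl 3-(benzyloxy)-6-hydroxy-4-methoxy-2-[(R)-2-(tert-butyldiphenylsilyloxy)tridecyl]benzoate | COC(=O)c1c(O)cc(OC)c(OCc2ccccc2)c1C[C@@H](CCCCCCCCCCC)O[Si](c1ccccc1)(c1ccccc1)C(C)(C)C | intermediate
13 | 4-(benzyloxy)-2-(hydroxymethyl)-5-methoxy-3-[(R)-2-(tert-butyldiphenylsilyloxy)tridecyl]phenol | OCc1c(O)cc(OC)c(OCc2ccccc2)c1C[C@@H](CCCCCCCCCCC)O[Si](c1ccccc1)(c1ccccc1)C(C)(C)C | intermediate
14 | 6-(benzyloxy)-7-methoxy-2,2-dimethyl-5-[(R)-2-(tert-butyldiphenylsilyloxy)tridecyl]-4H-1,3-benzodioxine | CC1(C)OCc2c(O1)cc(OC)c(OCc3ccccc3)c2C[C@@H](CCCCCCCCCCC)O[Si](c1ccccc1)(c1ccccc1)C(C)(C)C | intermediate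
15 | (R)-1-[6-(benzyloxy)-7-methoxy-2,2-dimethyl-4H-1,3-benzodioxin-5-yl]tridecan-2-ol | CC1(C)OCc2c(O1)cc(OC)c(OCc3ccccc3)c2C[C@@H](CCCCCCCCCCC)O | intermediate (not isolated)
16 | (R)-1-[6-(benzyloxy)-7-methoxy-2,2-dimethyl-4H-1,3-benzodioxin-5-yl]tridecan-2-yl acetate | CC1(C)OCc2c(O1)cc(OC)c(OCc3ccccc3)c2C[C@@H](CCCCCCCCCCC)OC(C)=O | intermediate
17 | (R)-1-[6-(benzyloxy)-3-hydroxy-2-(hydroxymethyl)-5-methoxyphenyl]tridecan-2-yl acetate | OCc1c(O)cc(OC)c(OCc2ccccc2)c1C[C@@H](CCCCCCCCCCC)OC(C)=O | intermediate
18 | (R)-1-[6-(benzyloxy)-2-formyl-3-hydroxy-5-methoxyphenyl]tridecan-2-yl acetate | O=Cc1c(O)cc(OC)c(OCc2ccccc2)c1C[C@@H](CCCCCCCCCCC)OC(C)=O | intermediate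
19 | (R)-1-(2-formyl-3,6-dihydroxy-5-methoxyphenyl)tridecan-2-yl acetate | CCCCCCCCCCC[C@H](Cc1c(O)c(OC)cc(O)c1C=O)OC(C)=O | target

## Step count and least certain steps

Total step count: 13. Longest linear sequence: 12 steps (steps 1 to 3 and 5 to 13, from 1); step 4 is a one-step side branch.

Step 6 (key step). The most likely failure is a sluggish conjugate addition to the donor-substituted β-carbon. That would let γ-deprotonation of the enone with expulsion of the silyloxide, or reversal of the Michael addition on heating, outrun the ring closure. Fallback: reverse the polarity of the first bond. Setting out from 4, Knoevenagel condensation with 9 (piperidine, AcOH, PhMe) should give dimethyl 2-[(R)-3-(tert-butyldiphenylsilyloxy)tetradecylidene]malonate F1, a much stronger acceptor. Amine-catalysed (pyrrolidine, enamine) Michael addition of commercial 1-(benzyloxy)propan-2-one, which reacts through its oxygen-bearing carbon, then forms C2-C3 instead of C1-C2. This comes back to the route at 10, which NaOMe in MeOH closes to 11 as in step 6; 7 and 8 are bypassed.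

Step 7. The most likely failure is cleavage of the silyl ether by the HI set free, followed by closure of the liberated C2' hydroxyl onto the C1 ester, so that a mixture results. Fallback: make that lactone the intermediate. Setting out from 12 (alone or mixed with its desilylated congeners), TBAF in THF should remove the silyl group and lactonize everything to (R)-5-(benzyloxy)-8-hydroxy-6-methoxy-3-undecylisochroman-1-one F2. LiAlH4 in THF then opens the lactone to 4-(benzyloxy)-2-(hydroxymethyl)-3-[(R)-2-hydroxytridecyl]-5-methoxyphenol F3. Me2C(OMe)2 with PPTS protects only the phenol/benzylic alcohol pair, and the route is rejoined at 15, which is acetylated to 16 under the second set of conditions of step 10.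

Step 5. The most likely failure is base-induced β-elimination of the silyloxide from the aldehyde, together with slow olefination by the hindered, doubly stabilized α-alkoxy phosphonate anion. Fallback: aldol addition and dehydration without a phosphonate. Setting out from 4, amine-catalysed aldol addition of 1-(benzyloxy)propan-2-one (used in excess) through its oxygen-bearing carbon should give (6R)-3-(benzyloxy)-4-hydroxy-6-(tert-butyldiphenylsilyloxy)heptadecan-2-one F4. MsCl and Et3N convert it into (6R)-3-(benzyloxy)-2-oxo-6-(tert-butyldiphenylsilyloxy)heptadecan-4-yl methanesulfonate F5, and DBU eliminates this to the enone, coming back to the route at 8.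

Step 13. The most likely failures are over-reduction of the aryl aldehyde during hydrogenolysis and air oxidation of the freed hydroquinone to the quinone during catalyst removal. Fallback: cleave the benzyl ether without a reductant and without a filtration. Setting out from 18, BCl3 with pentamethylbenzene as benzyl-cation scavenger in CH2Cl2 at −78 °C should give 19 directly. Acetates, aldehydes and aryl methyl ethers are known to tolerate these conditions, and no new compound lies on the way.

## Further compounds

F1 | step 6 | dimethyl 2-[(R)-3-(tert-butyldiphenylsilyloxy)tetradecylidene]malonate | CCCCCCCCCCC[C@H](CC=C(C(=O)OC)C(=O)OC)O[Si](c1ccccc1)(c1ccccc1)C(C)(C)C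
F2 | step 7 | (R)-5-(benzyloxy)-8-hydroxy-6-methoxy-3-undecylisochroman-1-one | O=C1O[C@H](CCCCCCCCCCC)Cc2c1c(O)cc(OC)c2OCc1ccccc1
F3 | step 7 | 4-(benzyloxy)-2-(hydroxymethyl)-3-[(R)-2-hydroxytridecyl]-5-methoxyphenol | OCc1c(O)cc(OC)c(OCc2ccccc2)c1C[C@@H](CCCCCCCCCCC)O
F4 | step 5 | (6R)-3-(benzyloxy)-4-hydroxy-6-(tert-butyldiphenylsilyloxy)heptadecan-2-one | CCCCCCCCCCC[C@H](CC(O)C(OCc1ccccc1)C(C)=O)O[Si](c1ccccc1)(c1ccccc1)C(C)(C)C
F5 | step 5 | (6R)-3-(benzyloxy)-2-oxo-6-(tert-butyldiphenylsilyloxy)heptadecan-4-yl methanesulfonate | CCCCCCCCCCC[C@H](CC(OS(C)(=O)=O)C(OCc1ccccc1)C(C)=O)O[Si](c1ccccc1)(c1ccccc1)C(C)(C)C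
F0 | step 13 | none | none
A1 | alternative 1 | (R)-2-[1-(2,5-diisopropoxy-3-methoxyphenyl)tridecan-2-yl]-4,4,5,5-tetramethyl-1,3,2-dioxaborolane | CCCCCCCCCCC[C@H](Cc1cc(OC(C)C)cc(OC)c1OC(C)C)B1OC(C)(C)C(C)(C)O1
A2 | alternative 1 | 1-bromo-2,5-diisopropoxy-3-methoxybenzene | Brc1cc(OC(C)C)cc(OC)c1OC(C)C
A3 | alternative 1 | 4,4,5,5-tetramethyl-2-vinyl-1,3,2-dioxaborolane | C=CB1OC(C)(C)C(C)(C)O1
A4 | alternative 1 | undecylmagnesium bromide | CCCCCCCCCCC[Mg]Br
A5 | alternative 2 | (R)-1-[3-(tert-butyldimethylsilyloxy)-2-formyl-6-hydroxy-5-methoxyphenyl]tridecan-2-yl acetate | CCCCCCCCCCC[C@H](Cc1c(O)c(OC)cc(O[Si](C)(C)C(C)(C)C)c1C=O)OC(C)=O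
A6 | alternative 2 | tert-butyl[(4-methoxyfuran-2-yl)oxy]dimethylsilane | COc1coc(O[Si](C)(C)C(C)(C)C)c1
A7 | alternative 2 | (R)-1-oxohexadec-2-yn-5-yl acetate | CCCCCCCCCCC[C@H](CC#CC=O)OC(C)=O
A8 | alternative 3 | 2-(diethoxymethyl)-5-methoxy-3-[(R)-2-(tert-butyldimethylsilyloxy)tridecyl]benzene-1,4-diol | CCCCCCCCCCC[C@H](Cc1c(O)c(OC)cc(O)c1C(OCC)OCC)O[Si](C)(C)C(C)(C)C
A9 | alternative 3 | 4-[(5R)-5-(tert-butyldimethylsilyloxy)-1,1-diethoxyhexadec-2-en-3-yl]-4-hydroxy-3-methoxycyclobut-2-en-1-one | CCCCCCCCCCC[C@H](CC(=CC(OCC)OCC)C1(O)C(OC)=CC1=O)O[Si](C)(C)C(C)(C)C
A10 | alternative 3 | tert-butyl{[(5R)-1,1-diethoxy-3-iodohexadec-2-en-5-yl]oxy}dimethylsilane | CCCCCCCCCCC[C@H](CC(I)=CC(OCC)OCC)O[Si](C)(C)C(C)(C)C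
A11 | alternative 3 | 3-methoxycyclobut-3-ene-1,2-dione | COC1=CC(=O)C1=O
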